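The data stem from a simulated flask on assumed constants.

**The leftover.** At 50.0 h in the south-east run, 64.4% of the solid substrate charged appears in neither reading, target nor starting material. I take it as still solid.

- south-east: solid substrate 1.5 M; partner 1.8 M; initiator 140 mM; run made earlier
- flask: solid substrate 1.5 M; partner 2.70 M; initiator 140 mM; time 40 h

south-east run (percent of the solid substrate charged)

| time / h | target / % | starting material / % |
|---|---|---|
| 4.00 | 2.9 | 0.1 |
| 6.00 | 4.3 | 0 |
| 8.00 | 5.5 | 0.6 |
| 15.0 | 11.1 | 0.8 |
| 20.0 | 14.5 | 0.1 |
| 30.0 | 21.4 | 0.6 |
| 50.0 | 35.2 | 0.4 |

(readings scatter by 0.5 percentage points)

- a species is counted by the solid substrate in it: one ended chains counts as two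
- given per volume of solution although it is solid: solid substrate
- the analysis behind the earlier runs scatters by 0.5 percentage points, standard deviation
- steps thought possible: first chain carrier -> ended carrier; starting material + initiating radical -> capped initiator + first chain carrier; 2 first chain carrier -> ended chains; solid substrate <-> starting material; starting material + second chain carrier -> by-product + first chain carrier; partner + first chain carrier -> target + second chain carrier; initiator -> 2 initiating radical
- at the start none of the solid substrate is in solution
- starting material means what is dissolved; the solid is not counted in it

1. how much target there is at 40 h, in percent of the solid substrate charged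
2. concentration of starting material in solution at 40 h, in percent of saturation

**Bench rule.** At 50.0 h the south-east run reads 0.4% of starting material against 35.2% of target. So I treat the chain as fast: what dissolves is used at once. Dissolving is then the rate-limiting step. The target readings of that run climb nearly in a straight line, though by my count, one partner for each target, partner falls by 29.3% of its charge. The first and last target readings give a slope of 0.0105 M h⁻¹. I call it the feed rate F, the concentration of solid substrate that dissolves and becomes target per hour.

**Its border.** The rule needs solid in the flask. The charge over F gives a solid lifetime T of 142 h, and the asked 40 h is about a quarter of that. The flask's partner, 2.70 M, exceeds its solid substrate, 1.5 M, so I expect the solid to end first. I keep F for the flask with more partner, which gives 28.1% of target. Saturation can't be read from these runs, so I commit to no figure for it.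

**The forecast.** It gives 28.7% of target, above my figure, and 5% of saturation, holding that “dissolution sets the rate”.

**The result.** The flask gives 29.0% of target and 0% of saturation, with 70.9% of the solid substrate still there.

    first chain carrier → ended carrier (k = 580 min⁻¹)
    starting material + initiating radical → capped initiator + first chain carrier (k = 1.40 × 10⁵ M⁻¹ min⁻¹)
    2 first chain carrier → ended chains (k = 5.00 × 10⁷ M⁻¹ s⁻¹)
    solid substrate ⇌ starting material, rate k4*(cs4 - [starting material]) while solid is left; crystals form when [starting material] > cs4 (solubility = 1.40 M, k = 1.30 × 10⁻⁴ min⁻¹)
    starting material + second chain carrier → by-product + first chain carrier (k = 23000 M⁻¹ min⁻¹)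
    partner + first chain carrier → target + second chain carrier (k = 58000 M⁻¹ min⁻¹)
    initiator → 2 initiating radical (k = 4.20 × 10⁻⁴ min⁻¹)

**The neighbour.** The same flask is read at 15 h. F gives 10.5% of target there. The neighbour flask holds 10.9%, with 89.1% of the solid substrate left.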